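**Plan**

- Locants: quinone ring C1–C4, fusion carbons C4a and C8a, benzo carbons C5–C8, side chain C1′–C16′. The unsubstituted benzo ring (C4a, C5–C8, C8a) is held to the rest only by C1–C8a and C4–C4a, and C1 and C4 both bear oxygen. That is the imprint of benzyne adding across the two α-carbons of a furan whose β-carbons carry the methyl group and the chain.
- Cuts, in retrosynthetic order: O–Si at C5′; the C1/C4 carbonyls back to a 1,4-oxygen bridge; C1–C8a and C4–C4a (aryne [4+2]); C3–C1′ (furyl–allyl coupling); C1′–C2′ and C3′–CH3 (alkyne methylalumination/formaldehyde); C4′–C5′ (propargylation of a C15 aldehyde).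
- Forward order: the chain is grown from farnesol (C15 aldehyde, C18 alkyne, C20 E-allylic bromide) and joined to 3-bromo-4-methylfuran. The carbocycle is then closed onto the furan by benzyne, the bridge is opened and oxidised to the quinone, and the silyl ether is removed last.
- Stereochemistry: C7′ and C11′ come from catalyst-controlled hydrogenation of the two E alkenes of farnesol. C5′ comes from a D-tartrate allenylboronate (reagent control). The E C2′=C3′ bond comes from syn-methylalumination. No later step touches these elements.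

Key step: step 9

Assumption: in step 1 the hand of the P,N ligand on iridium is taken to be the one that converts the E,E-triene into the 3R,7R alcohol; the sense is to be checked on 2 by optical rotation and the mirror-image ligand used if it is the reverse.

**Route**

Step 1
Reactants: 1 (2E,6E)-farnesol
Product: 2 (3R,7R)-3,7,11-trimethyldodecan-1-ol
Conditions: H2 (50 bar), [Ir(cod)(L)][B(C6H3(CF3)2)4] (1 mol %; cod = 1,5-cyclooctadiene, L = single enantiomer of 2-phenyl-7-(di-o-tolylphosphinooxy)-6,7-dihydro-5H-cyclopenta[b]pyridine), CH2Cl2, 25 °C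
Reagents that add atoms: none
Why: Iridium-catalysed asymmetric hydrogenation with a P,N ligand reduces trisubstituted alkenes that lack a coordinating group and is established on farnesol itself; the two E alkenes offer the same enantioface, so C3 and C7 are both set R by the catalyst, and the isopropylidene end gives no stereocentre.

Step 2
Reactants: 2 (3R,7R)-3,7,11-trimethyldodecan-1-ol
Product: 3 (3R,7R)-3,7,11-trimethyldodecanal
Conditions: PhI(OAc)2 (1.1 equiv), TEMPO (10 mol %), CH2Cl2, 25 °C
Reagents that add atoms: none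
Why: TEMPO-catalysed oxidation with PhI(OAc)2 should stop cleanly at the aldehyde, and the C3 centre is β to the carbonyl and so cannot epimerise.

Step 3
Reactants: 3 (3R,7R)-3,7,11-trimethyldodecanal
Product: 4 (4S,6R,10R)-6,10,14-trimethylpentadec-1-yn-4-ol
Conditions: propa-1,2-dienylboronic acid (1.5 equiv), diisopropyl D-tartrate (1.6 equiv), 4 Å MS, toluene, 25 °C; then 3, −78 °C, 20 h; H2O
Reagents that add atoms: propa-1,2-dienylboronic acid, C=C=CB(O)O
Why: Asymmetric propargylation with a tartrate-modified allenylboronate passes through a closed six-membered SE2′ transition state in which the D-tartrate ester is expected to direct the allenyl terminus to the Re face of the aldehyde, which sets C4 as S under reagent control with little bias from the remote C6 methyl.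

Step 4
Reactants: 4 (4S,6R,10R)-6,10,14-trimethylpentadec-1-yn-4-ol
Product: 5 tert-butyldimethyl{[(4S,6R,10R)-6,10,14-trimethylpentadec-1-yn-4-yl]oxy}silane
Conditions: TBSCl, imidazole, DMF, 25 °C
Reagents that add atoms: tert-butyldimethylsilyl chloride, CC(C)(C)[Si](C)(C)Cl
Why: Routine silylation of an unhindered secondary alcohol gives an ether that should withstand the organoaluminium, organocopper, fluoride and mild-acid steps ahead and keeps the hydroxyl away from the aryne.

Step 5
Reactants: 5 tert-butyldimethyl{[(4S,6R,10R)-6,10,14-trimethylpentadec-1-yn-4-yl]oxy}silane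
Product: 8 (2E,5S,7R,11R)-5-(tert-butyldimethylsilyloxy)-3,7,11,15-tetramethylhexadec-2-en-1-ol, via alkenylalane 6 (not isolated), via lithium alkenylalanate 7 (not isolated)
Conditions: Me3Al (2 equiv), Cp2ZrCl2 (0.25 equiv), ClCH2CH2Cl, 0 → 25 °C; volatiles removed; n-BuLi, THF–hexane, −78 → 0 °C; (CH2O)n, 25 °C; aq. potassium sodium tartrate
Reagents that add atoms: trimethylaluminium, C[Al](C)C; formaldehyde (from paraformaldehyde), C=O
Why: Zirconium-catalysed methylalumination (Negishi carboalumination) adds CH3 and Al syn across the terminal alkyne with aluminium on C1, and the alanate is hydroxymethylated by formaldehyde with retention, which fixes the C2=C3 bond as E; homopropargylic silyl ethers are tolerated substrates.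

Step 6
Reactants: 8 (2E,5S,7R,11R)-5-(tert-butyldimethylsilyloxy)-3,7,11,15-tetramethylhexadec-2-en-1-ol
Product: 9 (2E,5S,7R,11R)-1-bromo-5-(tert-butyldimethylsilyloxy)-3,7,11,15-tetramethylhexadec-2-ene
Conditions: CBr4, PPh3, CH2Cl2, −20 → 0 °C
Reagents that add atoms: tetrabromomethane, BrC(Br)(Br)Br
Why: The Appel reaction converts a primary allylic alcohol into the bromide under neutral conditions, without allylic transposition or loss of alkene geometry at low temperature.

Step 7
Reactants: 10 3,4-dibromofuran
Product: 12 3-bromo-4-methylfuran, via 3-bromo-4-lithiofuran 11 (not isolated)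
Conditions: n-BuLi (1.0 equiv), Et2O, −78 °C; MeI, −78 → 25 °C
Reagents that add atoms: iodomethane, CI
Why: Single bromine–lithium exchange on 3,4-dibromofuran at −78 °C followed by alkylation is the standard entry to 3-bromo-4-alkylfurans, the low temperature preventing loss of LiBr and migration of lithium to the α-position.

Step 8
Reactants: 12 3-bromo-4-methylfuran; 9 (2E,5S,7R,11R)-1-bromo-5-(tert-butyldimethylsilyloxy)-3,7,11,15-tetramethylhexadec-2-ene
Product: 15 3-methyl-4-[(2E,5S,7R,11R)-5-(tert-butyldimethylsilyloxy)-3,7,11,15-tetramethylhexadec-2-en-1-yl]furan, via 4-methyl-3-furyllithium 13 (not isolated), via 4-methyl-3-furylcopper 14 (not isolated)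
Conditions: 12 (1.5 equiv), n-BuLi, Et2O, −78 °C; CuBr·SMe2, −78 → −40 °C; 9, THF, −40 → 0 °C
Reagents that add atoms: none
Why: Bromine–lithium exchange, transmetalation to the arylcopper and copper-mediated allylic substitution (the coupling used to prenylate aryl metals) should deliver the furyl group to the unhindered primary carbon of 9 with the E alkene intact; no stereocentre is formed.

Step 9
Reactants: 15 3-methyl-4-[(2E,5S,7R,11R)-5-(tert-butyldimethylsilyloxy)-3,7,11,15-tetramethylhexadec-2-en-1-yl]furan; 16 2-(trimethylsilyl)phenyl trifluoromethanesulfonate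
Product: 18 2-methyl-3-[(2E,5S,7R,11R)-5-(tert-butyldimethylsilyloxy)-3,7,11,15-tetramethylhexadec-2-en-1-yl]-1,4-dihydro-1,4-epoxynaphthalene (both bridgehead diastereomers), via benzyne 17 (not isolated)
Conditions: CsF (3 equiv), MeCN–THF (2:1), 25 °C, 16 (1.5 equiv) added over 4 h; chromatography on Et3N-deactivated SiO2
Reagents that add atoms: none
Why: Fluoride attacks the silicon of 16 and triflate leaves from the adjacent carbon, so benzyne 17 is released slowly and is trapped at once by the electron-rich furan diene of 15 in a concerted suprafacial [4+2] cycloaddition, the aryne–furan Diels–Alder reaction, whose closest precedent is the union of benzyne from this same precursor with 3,4-dialkylfurans to give 1,4-epoxy-1,4-dihydronaphthalenes. The six-membered carbocycle closes by intermolecular cycloaddition, the C1–C8a and C4–C4a bonds forming together across the two furan α-carbons while the furan oxygen stays as the 1,4-bridge. The two bridgehead carbons become stereocentres whose relative configuration is fixed by the bridge; their sense relative to the distant chain centres is not controlled and need not be, because both are erased in step 10. The step needs chemoselectivity for the furan over the C2′=C3′ alkene (aryne ene reaction) and over the silyl ether: the furan is by far the fastest aryne trap present, slow addition keeps the aryne concentration low, and a secondary alkyl TBS ether should be inert to CsF under these conditions. Benzyne is symmetrical, so no regiochemical question arises.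

Step 10
Reactants: 18 2-methyl-3-[(2E,5S,7R,11R)-5-(tert-butyldimethylsilyloxy)-3,7,11,15-tetramethylhexadec-2-en-1-yl]-1,4-dihydro-1,4-epoxynaphthalene
Product: 21 2-[(2E,5S,7R,11R)-5-(tert-butyldimethylsilyloxy)-3,7,11,15-tetramethylhexadec-2-en-1-yl]-3-methylnaphthalene-1,4-dione, via 2-alkyl-3-methyl-1-naphthol 19 (not isolated), via 3-alkyl-2-methyl-1-naphthol 20 (not isolated)
Conditions: CF3CO2H (10 mol %), CH2Cl2, 0 °C; then aq. KH2PO4/K2HPO4 (pH 7), K2NO(SO3)2 (2.5 equiv), methyltrioctylammonium chloride (10 mol %), 25 °C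
Reagents that add atoms: potassium nitrosodisulfonate, [K+].[K+].[O]N(S(=O)(=O)[O-])S(=O)(=O)[O-]
Why: Catalytic acid opens the oxygen bridge at either bridgehead to an allylic–benzylic cation that loses a proton to give both 1-naphthols (the known isomerisation of 1,4-epoxy-1,4-dihydronaphthalenes), and each naphthol has an alkylated ortho position and a free para position, so Teuber oxidation with K2NO(SO3)2 should converge on the single 1,4-quinone without touching the alkene or the silyl ether.

Step 11
Reactants: 21 2-[(2E,5S,7R,11R)-5-(tert-butyldimethylsilyloxy)-3,7,11,15-tetramethylhexadec-2-en-1-yl]-3-methylnaphthalene-1,4-dione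
Product: 22 2-[(2E,5S,7R,11R)-5-hydroxy-3,7,11,15-tetramethylhexadec-2-en-1-yl]-3-methylnaphthalene-1,4-dione
Conditions: HF·pyridine, pyridine, THF, 0 → 25 °C
Reagents that add atoms: none
Why: Buffered HF·pyridine cleaves a secondary TBS ether without affecting the quinone or the alkene (basic fluoride is avoided because the C1′ hydrogens next to the quinone are base-sensitive), and the C–O bond at C5′ is not broken, so the S configuration is kept.

**Compound list**

1 | (2E,6E)-farnesol | CC(C)=CCC/C(C)=C/CC/C(C)=C/CO | starting material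
2 | (3R,7R)-3,7,11-trimethyldodecan-1-ol | OCC[C@H](C)CCC[C@H](C)CCCC(C)C | intermediate
3 | (3R,7R)-3,7,11-trimethyldodecanal | O=CC[C@H](C)CCC[C@H](C)CCCC(C)C | intermediate
4 | (4S,6R,10R)-6,10,14-trimethylpentadec-1-yn-4-ol | C#CC[C@@H](O)C[C@H](C)CCC[C@H](C)CCCC(C)C | intermediate
5 | tert-butyldimethyl{[(4S,6R,10R)-6,10,14-trimethylpentadec-1-yn-4-yl]oxy}silane | C#CC[C@@H](O[Si](C)(C)C(C)(C)C)C[C@H](C)CCC[C@H](C)CCCC(C)C | intermediate
6 | [(1E,4S,6R,10R)-4-(tert-butyldimethylsilyloxy)-2,6,10,14-tetramethylpentadec-1-en-1-yl]dimethylalane | C[Al](C)/C=C(\C)C[C@@H](O[Si](C)(C)C(C)(C)C)C[C@H](C)CCC[C@H](C)CCCC(C)C | intermediate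
7 | lithium butyl[(1E,4S,6R,10R)-4-(tert-butyldimethylsilyloxy)-2,6,10,14-tetramethylpentadec-1-en-1-yl]dimethylaluminate | [Li+].CCCC[Al-](C)(C)/C=C(\C)C[C@@H](O[Si](C)(C)C(C)(C)C)C[C@H](C)CCC[C@H](C)CCCC(C)C | intermediate
8 | (2E,5S,7R,11R)-5-(tert-butyldimethylsilyloxy)-3,7,11,15-tetramethylhexadec-2-en-1-ol | OC/C=C(\C)C[C@@H](O[Si](C)(C)C(C)(C)C)C[C@H](C)CCC[C@H](C)CCCC(C)C | intermediate
9 | (2E,5S,7R,11R)-1-bromo-5-(tert-butyldimethylsilyloxy)-3,7,11,15-tetramethylhexadec-2-ene | BrC/C=C(\C)C[C@@H](O[Si](C)(C)C(C)(C)C)C[C@H](C)CCC[C@H](C)CCCC(C)C | intermediate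
10 | 3,4-dibromofuran | Brc1cocc1Br | starting material
11 | 3-bromo-4-lithiofuran | [Li]c1cocc1Br | intermediate
12 | 3-bromo-4-methylfuran | Cc1cocc1Br | intermediate
13 | (4-methylfuran-3-yl)lithium | [Li]c1cocc1C | intermediate
14 | (4-methylfuran-3-yl)copper | [Cu]c1cocc1C | intermediate
15 | 3-methyl-4-[(2E,5S,7R,11R)-5-(tert-butyldimethylsilyloxy)-3,7,11,15-tetramethylhexadec-2-en-1-yl]furan | Cc1cocc1C/C=C(\C)C[C@@H](O[Si](C)(C)C(C)(C)C)C[C@H](C)CCC[C@H](C)CCCC(C)C | intermediate
16 | 2-(trimethylsilyl)phenyl trifluoromethanesulfonate | C[Si](C)(C)c1ccccc1OS(=O)(=O)C(F)(F)F | starting material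
17 | benzyne (1,2-didehydrobenzene) | C1=CC=CC#C1 | intermediate
18 | 2-methyl-3-[(2E,5S,7R,11R)-5-(tert-butyldimethylsilyloxy)-3,7,11,15-tetramethylhexadec-2-en-1-yl]-1,4-dihydro-1,4-epoxynaphthalene (both bridgehead diastereomers, bridgeheads left unspecified) | CC1=C(C/C=C(\C)C[C@@H](O[Si](C)(C)C(C)(C)C)C[C@H](C)CCC[C@H](C)CCCC(C)C)C2OC1c1ccccc12 | intermediate
19 | 2-[(2E,5S,7R,11R)-5-(tert-butyldimethylsilyloxy)-3,7,11,15-tetramethylhexadec-2-en-1-yl]-3-methylnaphthalen-1-ol | Cc1cc2ccccc2c(O)c1C/C=C(\C)C[C@@H](O[Si](C)(C)C(C)(C)C)C[C@H](C)CCC[C@H](C)CCCC(C)C | intermediate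
20 | 3-[(2E,5S,7R,11R)-5-(tert-butyldimethylsilyloxy)-3,7,11,15-tetramethylhexadec-2-en-1-yl]-2-methylnaphthalen-1-ol | Cc1c(O)c2ccccc2cc1C/C=C(\C)C[C@@H](O[Si](C)(C)C(C)(C)C)C[C@H](C)CCC[C@H](C)CCCC(C)C | intermediate
21 | 2-[(2E,5S,7R,11R)-5-(tert-butyldimethylsilyloxy)-3,7,11,15-tetramethylhexadec-2-en-1-yl]-3-methylnaphthalene-1,4-dione | CC1=C(C/C=C(\C)C[C@@H](O[Si](C)(C)C(C)(C)C)C[C@H](C)CCC[C@H](C)CCCC(C)C)C(=O)c2ccccc2C1=O | intermediate
22 | 2-[(2E,5S,7R,11R)-5-hydroxy-3,7,11,15-tetramethylhexadec-2-en-1-yl]-3-methylnaphthalene-1,4-dione | CC1=C(C/C=C(\C)C[C@@H](O)C[C@H](C)CCC[C@H](C)CCCC(C)C)C(=O)c2ccccc2C1=O | target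

**Count**

Total steps: 11. Longest linear sequence: 10 steps (steps 1–6 and 8–11, from 1).

**Steps most likely to fail, with fallbacks**

Step 3. The tartrate ester may give incomplete facial control in the allenylboration, and the resulting C4 epimers would be hard to separate. The fallback sets C4 by resolution and sets out from 3.
- 3 would be methylenated with dimethylsulfonium methylide (Me3SI, NaH, DMSO–THF; Corey–Chaykovsky reaction) to 2-[(2R,6R)-2,6,10-trimethylundecyl]oxirane F1, formed as both epimers at the oxirane carbon.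
- Hydrolytic kinetic resolution with (S,S)-N,N′-bis(3,5-di-tert-butylsalicylidene)cyclohexane-1,2-diaminocobalt acetate and 0.55 equiv of water should hydrolyse the 2R epimer to the diol and leave (2S)-2-[(2R,6R)-2,6,10-trimethylundecyl]oxirane F2, which is easily separated from the diol.
- Lithium acetylide–ethylenediamine complex in DMSO should open F2 at its CH2 terminus, leaving the carbinol centre untouched, and the sequence returns to the route at 4.

Step 8. The furyl metal may lose positional integrity (lithium migrating from C3 to C2 of the furan before transmetalation) or substitution may occur at the tertiary end of the allyl system. The fallback reverses the polarity and forms C1′–C2′ instead; it sets out from 12 and 5.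
- 13, generated from 12 as in step 8, would be formylated with DMF to 4-methylfuran-3-carbaldehyde F3.
- F3 would be reduced with NaBH4 in MeOH to (4-methylfuran-3-yl)methanol F4.
- F4 would be converted with MsCl, LiCl and 2,4,6-collidine in DMF into 3-(chloromethyl)-4-methylfuran F5.
- The alkenylalane 6, made from 5 exactly as in step 5, would be coupled with F5 under Pd(PPh3)4 catalysis in THF (Negishi coupling of alkenylalanes with benzylic-type chlorides). The alkene geometry is already fixed by the carbometalation, and the sequence returns to the route at 15.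

Step 10. The acid may act beyond the oxygen bridge: the new hydroxyl of 19 may add to the C2′=C3′ alkene (chroman closure), or the silyl ether may be lost. The fallback carries out the aryne cycloaddition, ring opening and oxidation before the chain is attached; it sets out from 12 and 16 and uses 9.
- 12 and benzyne 17 (from 16, CsF, MeCN) should give 2-bromo-3-methyl-1,4-dihydro-1,4-epoxynaphthalene F6.
- HCl in MeOH would isomerise F6 to 2-bromo-3-methylnaphthalen-1-ol F7 and 3-bromo-2-methylnaphthalen-1-ol F8.
- K2NO(SO3)2 would oxidise both to 2-bromo-3-methylnaphthalene-1,4-dione F9.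
- Na2S2O4 would reduce F9 to 2-bromo-3-methylnaphthalene-1,4-diol F10, which would be methylated (Me2SO4, KOH) to 2-bromo-1,4-dimethoxy-3-methylnaphthalene F11.
- n-BuLi at −78 °C would give (1,4-dimethoxy-3-methylnaphthalen-2-yl)lithium F12, and CuBr·SMe2 the corresponding (1,4-dimethoxy-3-methylnaphthalen-2-yl)copper F13.
- Alkylation of F13 with 9 should give tert-butyl{[(2E,5S,7R,11R)-1-(1,4-dimethoxy-3-methylnaphthalen-2-yl)-3,7,11,15-tetramethylhexadec-2-en-5-yl]oxy}dimethylsilane F14.
- Oxidative demethylation with (NH4)2Ce(NO3)6 in MeCN–H2O at 0 °C returns to the route at 21.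

**Further compounds**

F1 | step 3 | 2-[(2R,6R)-2,6,10-trimethylundecyl]oxirane (both epimers at the oxirane carbon) | C1OC1C[C@H](C)CCC[C@H](C)CCCC(C)C
F2 | step 3 | (2S)-2-[(2R,6R)-2,6,10-trimethylundecyl]oxirane | C1O[C@H]1C[C@H](C)CCC[C@H](C)CCCC(C)C
F3 | step 8 | 4-methylfuran-3-carbaldehyde | Cc1cocc1C=O
F4 | step 8 | (4-methylfuran-3-yl)methanol | Cc1cocc1CO
F5 | step 8 | 3-(chloromethyl)-4-methylfuran | Cc1cocc1CCl
F6 | step 10 | 2-bromo-3-methyl-1,4-dihydro-1,4-epoxynaphthalene (racemic) | CC1=C(Br)C2OC1c1ccccc12
F7 | step 10 | 2-bromo-3-methylnaphthalen-1-ol | Cc1cc2ccccc2c(O)c1Br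
F8 | step 10 | 3-bromo-2-methylnaphthalen-1-ol | Cc1c(O)c2ccccc2cc1Br
F9 | step 10 | 2-bromo-3-methylnaphthalene-1,4-dione | CC1=C(Br)C(=O)c2ccccc2C1=O
F10 | step 10 | 2-bromo-3-methylnaphthalene-1,4-diol | Cc1c(O)c2ccccc2c(O)c1Br
F11 | step 10 | 2-bromo-1,4-dimethoxy-3-methylnaphthalene | COc1c(C)c(Br)c(OC)c2ccccc12
F12 | step 10 | (1,4-dimethoxy-3-methylnaphthalen-2-yl)lithium | COc1c(C)c([Li])c(OC)c2ccccc12
F13 | step 10 | (1,4-dimethoxy-3-methylnaphthalen-2-yl)copper | COc1c(C)c([Cu])c(OC)c2ccccc12
F14 | step 10 | tert-butyl{[(2E,5S,7R,11R)-1-(1,4-dimethoxy-3-methylnaphthalen-2-yl)-3,7,11,15-tetramethylhexadec-2-en-5-yl]oxy}dimethylsilane | COc1c(C)c(C/C=C(\C)C[C@@H](O[Si](C)(C)C(C)(C)C)C[C@H](C)CCC[C@H](C)CCCC(C)C)c(OC)c2ccccc12
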